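## Retrosynthetic overview

1. The carbocyclic ring B (C1, C9, C5, C6, C7, C8) is closed last through the C1–C8 bond: a tertiary C8 cation attacks C1 of the dearomatised acylphloroglucinol, as in the presumed biogenesis.
2. The C8 cation is stored in, and released by acid from, the O-cyclised isomer (a 2,2-dimethylchroman, O9–C8). This chroman ring also steers the C5 alkylation trans to the C7 prenyl group, which translates into the 7-endo bicycle.
3. The C5 quaternary centre is made by alkylative dearomatisation with the side-chain triflate, whose isopropenyl and carbinol groups are masked together as an iodomethyl-oxolane (opened again with zinc).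
4. Both ten-carbon units come from (S)-lavandulol (Evans alkylation); the side-chain carbinol comes from a Shi epoxidation; the aryl ketone comes from a Hoesch acylation.
5. Ring order: aromatic ring (from phloroglucinol), then pyran ring (O9–C8), then carbocyclic ring B (C1–C8) with loss of the pyran ring in the same step.

Assumption: atom labels follow the bicyclic target throughout (C1 prenylated bridgehead, C3 aroyl carbon, C5 side-chain bridgehead, C7 endo-prenyl carbon, C8 CMe2, C9 bridging carbonyl carbon, O9 its oxygen), and the target is taken as the C4-enol tautomer drawn.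

## Route

Step 1
Reactants: 1 (S)-4-benzyloxazolidin-2-one; 2 3-methylbut-2-enoyl chloride
Product: 3 (S)-4-benzyl-3-(3-methylbut-2-enoyl)oxazolidin-2-one
Conditions: n-BuLi, THF, −78 °C, then 2, −78 to 0 °C
Reagents that add atoms: 3-methylbut-2-enoyl chloride (2), CC(C)=CC(Cl)=O
Why: N-acylation of the lithiated Evans oxazolidinone by the acid chloride is fast at low temperature and does not touch the auxiliary stereocentre (imide formation).

Step 2
Reactants: 3 (S)-4-benzyl-3-(3-methylbut-2-enoyl)oxazolidin-2-one; 4 prenyl bromide (1-bromo-3-methylbut-2-ene)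
Product: 5 (S)-4-benzyl-3-[(2S)-5-methyl-2-(prop-1-en-2-yl)hex-4-enoyl]oxazolidin-2-one
Conditions: NaN(SiMe3)2, THF, −78 °C, then 4, −78 to −40 °C
Reagents that add atoms: prenyl bromide (4), CC(C)=CCBr
Why: Evans asymmetric alkylation: γ-deprotonation gives the chelated Z-dienolate, which is prenylated at the α-carbon on the face opposite the benzyl group, setting the (2S) centre and shifting the alkene into the isopropenyl position.

Step 3
Reactants: 5 (S)-4-benzyl-3-[(2S)-5-methyl-2-(prop-1-en-2-yl)hex-4-enoyl]oxazolidin-2-one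
Product: 6 (S)-lavandulol [(2S)-5-methyl-2-(prop-1-en-2-yl)hex-4-en-1-ol]
Conditions: LiBH4, H2O (1 equiv), Et2O, 0 °C
Reagents that add atoms: none
Why: Reductive cleavage of the imide with LiBH4 gives the primary alcohol without touching the α-centre or the alkenes and releases the auxiliary.

Step 4
Reactants: 6 (S)-lavandulol
Product: 7 (S)-lavandulyl triflate [(2S)-5-methyl-2-(prop-1-en-2-yl)hex-4-en-1-yl trifluoromethanesulfonate]
Conditions: Tf2O, 2,6-lutidine, CH2Cl2, −78 °C; filtered cold through silica and used at once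
Reagents that add atoms: triflic anhydride, O=S(=O)(OS(=O)(=O)C(F)(F)F)C(F)(F)F
Why: O-sulfonylation of the primary alcohol gives the one leaving group reactive enough for phenoxide C-alkylation at a β-branched carbon, and the stereocentre is not involved.

Step 5
Reactants: 8 phloroglucinol; 9 3,4-dihydroxybenzonitrile
Product: 11 maclurin [(3,4-dihydroxyphenyl)(2,4,6-trihydroxyphenyl)methanone], via ketiminium chloride 10 (not isolated)
Conditions: ZnCl2, HCl (g), Et2O, 0 °C; then H2O, 100 °C
Reagents that add atoms: 3,4-dihydroxybenzonitrile (9), N#Cc1ccc(O)c(O)c1; water, O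
Why: Houben–Hoesch acylation: the nitrilium ion attacks the symmetric, strongly activated phloroglucinol once, and hydrolysis of the ketiminium salt gives the benzophenone.

Step 6
Reactants: 11 maclurin
Product: 12 silylene-protected maclurin [ArSi–C(O)–(2,4,6-trihydroxyphenyl); ArSi = 2,2-di-tert-butyl-1,3,2-benzodioxasilol-5-yl]
Conditions: tBu2Si(OTf)2 (1.05 equiv), 2,6-lutidine, DMF, 0 °C
Reagents that add atoms: di-tert-butylsilyl bis(trifluoromethanesulfonate), CC(C)(C)[Si](OS(=O)(=O)C(F)(F)F)(OS(=O)(=O)C(F)(F)F)C(C)(C)C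
Why: Only the ortho-diol can close a five-membered cyclic silylene, whereas the meta-disposed, carbonyl-chelated phenols of the other ring cannot (cyclic silylene protection of a catechol).

Step 7
Reactants: 12 silylene-protected maclurin; 7 (S)-lavandulyl triflate
Product: 13 ArSi {2,4,6-trihydroxy-3-[(2R)-5-methyl-2-(prop-1-en-2-yl)hex-4-en-1-yl]phenyl} ketone (lavandulyl chain on C5; CIP label R but same geometry as in 6)
Conditions: 12 (2 equiv), LiN(SiMe3)2 (6 equiv), toluene–THF, −78 to 0 °C, then 7 (1 equiv)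
Reagents that add atoms: (S)-lavandulyl triflate (7), C=C(C)[C@H](CC=C(C)C)COS(=O)(=O)C(F)(F)F
Why: ortho-C-alkylation of the lithium phenoxide by SN2 at the primary triflate (tight lithium ion pairs favour C over O, and excess 12 limits double alkylation), with the chain stereocentre untouched.

Step 8
Reactants: 13 C5-lavandulyl benzophenone
Product: 14 ArSi (3R)-5,7-dihydroxy-2,2-dimethyl-3-(3-methylbut-2-en-1-yl)chroman-6-yl ketone (pyran ring O9–C8–C7–C6–C5)
Conditions: TsOH·H2O (10 mol %), CH2Cl2, 0 °C to rt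
Reagents that add atoms: none
Why: Acid-catalysed Markovnikov hydroalkoxylation: the tertiary cation from the isopropenyl group is trapped by O9, the only phenol not hydrogen-bonded to the aroyl carbonyl, faster than it can lose the C7 proton, so C7 keeps its configuration.

Step 9
Reactants: 14 chroman
Product: 15 ArSi (3R)-8-bromo-5,7-dihydroxy-2,2-dimethyl-3-(3-methylbut-2-en-1-yl)chroman-6-yl ketone (bromine on C1)
Conditions: NBS (1.0 equiv), CH2Cl2, −78 °C
Reagents that add atoms: N-bromosuccinimide, O=C1CCC(=O)N1Br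
Why: Electrophilic aromatic bromination takes the single free, doubly activated ring position well below the temperature at which NBS attacks the trisubstituted alkene, and the bromine blocks C1 for step 14.

Step 10
Reactants: 6 (S)-lavandulol
Product: 16 (2S)-2-{[(2R)-3,3-dimethyloxiran-2-yl]methyl}-3-methylbut-3-en-1-ol
Conditions: D-fructose-derived Shi ketone (30 mol %), Oxone, K2CO3, Bu4NHSO4, MeCN–CH2(OMe)2–aqueous buffer pH 10.5, −5 °C
Reagents that add atoms: Oxone (active component KHSO5), [K+].[O-]S(=O)(=O)OO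
Why: Shi epoxidation: the chiral dioxirane oxidises the electron-rich trisubstituted alkene in preference to the 1,1-disubstituted one through the spiro transition state, setting the (R) configuration at the future carbinol carbon.

Step 11
Reactants: 16 epoxy alcohol
Product: 17 (2S,4R)-5-methyl-2-(prop-1-en-2-yl)hex-5-ene-1,4-diol
Conditions: Et2Al(NC9H18) (diethylaluminium 2,2,6,6-tetramethylpiperidide, 3.5 equiv), toluene, 0 °C
Reagents that add atoms: none
Why: Yamamoto-type isomerisation of an epoxide to an allylic alcohol: the aluminium amide removes a methyl proton syn to the coordinated oxygen, and the C–O bond at the secondary carbon is never broken, so the (R) carbinol forms with retention.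

Step 12
Reactants: 17 diol
Product: 18 [(3R,5R)-2-(iodomethyl)-2-methyl-5-(prop-1-en-2-yl)oxolan-3-yl]methanol (both C2 epimers)
Conditions: I2, NaHCO3, MeCN, 0 °C
Reagents that add atoms: iodine, II
Why: 5-exo iodoetherification: the secondary hydroxyl adds to the iodonium ion of the 1,3-related isopropenyl group (the oxygen-deactivated allylic alkene and the four-membered mode of the primary hydroxyl are slower), masking both groups in a form that zinc reopens; the new quaternary centre is erased again in step 17.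

Step 13
Reactants: 18 iodomethyl-oxolane alcohol
Product: 19 [(3R,5R)-2-(iodomethyl)-2-methyl-5-(prop-1-en-2-yl)oxolan-3-yl]methyl trifluoromethanesulfonate
Conditions: Tf2O, 2,6-lutidine, CH2Cl2, −78 °C; used at once
Reagents that add atoms: triflic anhydride, O=S(=O)(OS(=O)(=O)C(F)(F)F)C(F)(F)F
Why: Triflation of the primary alcohol; the neopentyl-type iodide and the ring stereocentres are inert.

Step 14
Reactants: 15 bromochroman; 19 oxolane triflate
Product: 20 (3R,4aR)-6-(ArSi-carbonyl)-8-bromo-7-hydroxy-4a-{[(3S,5R)-2-(iodomethyl)-2-methyl-5-(prop-1-en-2-yl)oxolan-3-yl]methyl}-2,2-dimethyl-3-(3-methylbut-2-en-1-yl)-3,4-dihydro-2H-chromen-5(4aH)-one (C5 side chain trans to the C7 prenyl group)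
Conditions: 15 (1.5 equiv), LiN(SiMe3)2 (3.1 equiv), toluene–THF, −78 °C, then 19, −78 to 0 °C
Reagents that add atoms: oxolane triflate (19), O=S(=O)(OC[C@H]1C[C@H](C(C)=C)OC1(C)CI)C(F)(F)F
Why: Proposed new method: alkylative dearomatisation of the chroman dianion at the ring-fusion carbon C5, the only nucleophilic carbon left once C1 carries bromine and C3 the aroyl group; the electrophile enters axially on the half-chair pyran ring on the face anti to the pseudo-equatorial C7 prenyl group, setting C5 trans to C7; closest known reaction: LiN(SiMe3)2-mediated alkylative dearomatisation of acylphloroglucinols with allylic halides or alkyl triflates.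

Step 15
Reactants: 20 bromodienone; 21 tributyl(3-methylbut-2-en-1-yl)stannane
Product: 22 the 8-(3-methylbut-2-en-1-yl) analogue of 20 (prenyl on C1 in place of bromine; otherwise unchanged)
Conditions: Pd2(dba)3 (5 mol %), AsPh3, CuI, DMF, 40 °C
Reagents that add atoms: tributyl(3-methylbut-2-en-1-yl)stannane (21), CCCC[Sn](CCCC)(CCCC)CC=C(C)C
Why: Stille coupling: zerovalent palladium inserts into the vinylic C–Br bond and the prenyl group is transferred from tin through its unsubstituted terminus, while the neopentyl-type iodide does not undergo oxidative addition.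

Step 16
Reactants: 22 prenylated pyranodienone
Product: 23 (1R,5S,7R)-3-(ArSi-carbonyl)-4-hydroxy-5-{[(3S,5R)-2-(iodomethyl)-2-methyl-5-(prop-1-en-2-yl)oxolan-3-yl]methyl}-8,8-dimethyl-1,7-bis(3-methylbut-2-en-1-yl)bicyclo[3.3.1]non-3-ene-2,9-dione (7-endo; CIP label at C5 differs from the target only through the mask)
Conditions: HCO2H–CH2Cl2 (1:1), 0 °C to rt
Reagents that add atoms: none
Why: Proposed new method: formic acid protonates the enol ether at C1 and the tertiary O9–C8 bond ionises (reverse hydroalkoxylation); the C8 cation, still tethered through C6–C7 to C5, recombines with the re-formed C1 enol carbon in a net 1,3 O-to-C shift that is irreversible, while every O-cyclised form re-ionises; because C5 and C7 are already fixed trans, the chain can close only from its own face, which gives the 7-endo ring B and sets the C1 bridgehead, and the masked side chain has no alkene that could compete or close onto the enol; closest known reaction: the biomimetic formic acid-mediated cation cyclisation of dearomatised lavandulyl acylphloroglucinols.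

Step 17
Reactants: 23 masked bicycle
Product: 24 (1R,5R,7R)-3-(ArSi-carbonyl)-4-hydroxy-5-[(2S,4R)-4-hydroxy-5-methyl-2-(prop-1-en-2-yl)hex-5-en-1-yl]-8,8-dimethyl-1,7-bis(3-methylbut-2-en-1-yl)bicyclo[3.3.1]non-3-ene-2,9-dione
Conditions: Zn dust, AcOH, EtOH, 40 °C
Reagents that add atoms: none
Why: Zinc inserts into the C–I bond and β-elimination of the ring alkoxide (Boord-type reductive ring opening) regenerates the isopropenyl group and the free (R)-carbinol with both side-chain stereocentres untouched.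

Step 18
Reactants: 24 silylene-protected target
Product: 25 target, (1R,5R,7R)-3-(3,4-dihydroxybenzoyl)-4-hydroxy-5-[(2S,4R)-4-hydroxy-5-methyl-2-(prop-1-en-2-yl)hex-5-en-1-yl]-8,8-dimethyl-1,7-bis(3-methylbut-2-en-1-yl)bicyclo[3.3.1]non-3-ene-2,9-dione
Conditions: Et3N·3HF, THF, 0 °C to rt
Reagents that add atoms: none
Why: Fluoride-driven cleavage of the cyclic silylene frees the catechol under near-neutral conditions that avoid acid-induced closure of the enol onto the isopropenyl group.

## Compound list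

1 | (S)-4-benzyloxazolidin-2-one | O=C1N[C@@H](Cc2ccccc2)CO1 | starting material
2 | 3-methylbut-2-enoyl chloride | CC(C)=CC(Cl)=O | starting material
3 | (S)-4-benzyl-3-(3-methylbut-2-enoyl)oxazolidin-2-one | CC(C)=CC(=O)N1[C@@H](Cc2ccccc2)COC1=O | intermediate
4 | prenyl bromide (1-bromo-3-methylbut-2-ene) | CC(C)=CCBr | starting material
5 | (S)-4-benzyl-3-[(2S)-5-methyl-2-(prop-1-en-2-yl)hex-4-enoyl]oxazolidin-2-one | C=C(C)[C@H](CC=C(C)C)C(=O)N1[C@@H](Cc2ccccc2)COC1=O | intermediate
6 | (S)-lavandulol, (2S)-5-methyl-2-(prop-1-en-2-yl)hex-4-en-1-ol | C=C(C)[C@H](CC=C(C)C)CO | intermediate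
7 | (S)-lavandulyl trifluoromethanesulfonate | C=C(C)[C@H](CC=C(C)C)COS(=O)(=O)C(F)(F)F | intermediate
8 | phloroglucinol | Oc1cc(O)cc(O)c1 | starting material
9 | 3,4-dihydroxybenzonitrile | N#Cc1ccc(O)c(O)c1 | starting material
10 | (3,4-dihydroxyphenyl)(2,4,6-trihydroxyphenyl)methaniminium chloride | [NH2+]=C(c1ccc(O)c(O)c1)c1c(O)cc(O)cc1O.[Cl-] | intermediate
11 | maclurin, (3,4-dihydroxyphenyl)(2,4,6-trihydroxyphenyl)methanone | O=C(c1ccc(O)c(O)c1)c1c(O)cc(O)cc1O | intermediate
12 | (2,2-di-tert-butyl-1,3,2-benzodioxasilol-5-yl)(2,4,6-trihydroxyphenyl)methanone | O=C(c1ccc2O[Si](C(C)(C)C)(C(C)(C)C)Oc2c1)c1c(O)cc(O)cc1O | intermediate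
13 | (2,2-di-tert-butyl-1,3,2-benzodioxasilol-5-yl){2,4,6-trihydroxy-3-[(2R)-5-methyl-2-(prop-1-en-2-yl)hex-4-en-1-yl]phenyl}methanone | C=C(C)[C@H](CC=C(C)C)Cc1c(O)cc(O)c(C(=O)c2ccc3O[Si](C(C)(C)C)(C(C)(C)C)Oc3c2)c1O | intermediate
14 | (2,2-di-tert-butyl-1,3,2-benzodioxasilol-5-yl)[(3R)-5,7-dihydroxy-2,2-dimethyl-3-(3-methylbut-2-en-1-yl)chroman-6-yl]methanone | O=C(c1ccc2O[Si](C(C)(C)C)(C(C)(C)C)Oc2c1)c1c(O)cc2OC(C)(C)[C@H](CC=C(C)C)Cc2c1O | intermediate
15 | [(3R)-8-bromo-5,7-dihydroxy-2,2-dimethyl-3-(3-methylbut-2-en-1-yl)chroman-6-yl](2,2-di-tert-butyl-1,3,2-benzodioxasilol-5-yl)methanone | O=C(c1ccc2O[Si](C(C)(C)C)(C(C)(C)C)Oc2c1)c1c(O)c(Br)c2OC(C)(C)[C@H](CC=C(C)C)Cc2c1O | intermediate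
16 | (2S)-2-{[(2R)-3,3-dimethyloxiran-2-yl]methyl}-3-methylbut-3-en-1-ol | OC[C@@H](C[C@@H]1C(C)(C)O1)C(C)=C | intermediate
17 | (2S,4R)-5-methyl-2-(prop-1-en-2-yl)hex-5-ene-1,4-diol | OC[C@@H](C[C@@H](O)C(C)=C)C(C)=C | intermediate
18 | [(3R,5R)-2-(iodomethyl)-2-methyl-5-(prop-1-en-2-yl)oxolan-3-yl]methanol, both C2 epimers | OC[C@H]1C[C@H](C(C)=C)OC1(C)CI | intermediate
19 | [(3R,5R)-2-(iodomethyl)-2-methyl-5-(prop-1-en-2-yl)oxolan-3-yl]methyl trifluoromethanesulfonate | O=S(=O)(OC[C@H]1C[C@H](C(C)=C)OC1(C)CI)C(F)(F)F | intermediate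
20 | (3R,4aR)-8-bromo-6-[(2,2-di-tert-butyl-1,3,2-benzodioxasilol-5-yl)carbonyl]-7-hydroxy-4a-{[(3S,5R)-2-(iodomethyl)-2-methyl-5-(prop-1-en-2-yl)oxolan-3-yl]methyl}-2,2-dimethyl-3-(3-methylbut-2-en-1-yl)-3,4-dihydro-2H-chromen-5(4aH)-one | O=C(c1ccc2O[Si](C(C)(C)C)(C(C)(C)C)Oc2c1)C1=C(O)C(Br)=C2OC(C)(C)[C@H](CC=C(C)C)C[C@]2(C[C@H]3C[C@H](C(C)=C)OC3(C)CI)C1=O | intermediate
21 | tributyl(3-methylbut-2-en-1-yl)stannane | CCCC[Sn](CCCC)(CCCC)CC=C(C)C | starting material
22 | (3R,4aR)-6-[(2,2-di-tert-butyl-1,3,2-benzodioxasilol-5-yl)carbonyl]-7-hydroxy-4a-{[(3S,5R)-2-(iodomethyl)-2-methyl-5-(prop-1-en-2-yl)oxolan-3-yl]methyl}-2,2-dimethyl-3,8-bis(3-methylbut-2-en-1-yl)-3,4-dihydro-2H-chromen-5(4aH)-one | O=C(c1ccc2O[Si](C(C)(C)C)(C(C)(C)C)Oc2c1)C1=C(O)C(CC=C(C)C)=C2OC(C)(C)[C@H](CC=C(C)C)C[C@]2(C[C@H]3C[C@H](C(C)=C)OC3(C)CI)C1=O | intermediate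
23 | (1R,5S,7R)-3-[(2,2-di-tert-butyl-1,3,2-benzodioxasilol-5-yl)carbonyl]-4-hydroxy-5-{[(3S,5R)-2-(iodomethyl)-2-methyl-5-(prop-1-en-2-yl)oxolan-3-yl]methyl}-8,8-dimethyl-1,7-bis(3-methylbut-2-en-1-yl)bicyclo[3.3.1]non-3-ene-2,9-dione | ICC5(C)O[C@@H](C(C)=C)C[C@@H]5C[C@@]12C[C@@H](CC=C(C)C)C(C)(C)[C@@](CC=C(C)C)(C(=O)C(C(=O)c3ccc4O[Si](C(C)(C)C)(C(C)(C)C)Oc4c3)=C1O)C2=O | intermediate
24 | (1R,5R,7R)-3-[(2,2-di-tert-butyl-1,3,2-benzodioxasilol-5-yl)carbonyl]-4-hydroxy-5-[(2S,4R)-4-hydroxy-5-methyl-2-(prop-1-en-2-yl)hex-5-en-1-yl]-8,8-dimethyl-1,7-bis(3-methylbut-2-en-1-yl)bicyclo[3.3.1]non-3-ene-2,9-dione | C=C(C)[C@H](C[C@@H](O)C(=C)C)C[C@@]12C[C@@H](CC=C(C)C)C(C)(C)[C@@](CC=C(C)C)(C(=O)C(C(=O)c3ccc4O[Si](C(C)(C)C)(C(C)(C)C)Oc4c3)=C1O)C2=O | intermediate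
25 | (1R,5R,7R)-3-(3,4-dihydroxybenzoyl)-4-hydroxy-5-[(2S,4R)-4-hydroxy-5-methyl-2-(prop-1-en-2-yl)hex-5-en-1-yl]-8,8-dimethyl-1,7-bis(3-methylbut-2-en-1-yl)bicyclo[3.3.1]non-3-ene-2,9-dione | C=C(C)[C@H](C[C@@H](O)C(=C)C)C[C@@]12C[C@@H](CC=C(C)C)C(C)(C)[C@@](CC=C(C)C)(C(=O)C(C(=O)c3ccc(O)c(O)c3)=C1O)C2=O | target

## Step count and risks

Total steps: 18. Longest linear sequence: 12 (steps 1, 2, 3, 10, 11, 12, 13, 14, 15, 16, 17, 18).

The three steps most likely to fail are step 14, step 16 and step 15.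

Step 14 asks a hindered ring-fusion carbon to displace a β-branched triflate. O-alkylation and incomplete facial control are the likely losses. The fallback drops the chroman-directed alkylation and sets out from 13. NBS brominates C1 of 13 to the open-chain aryl bromide F1. The lithium trianion of F1 is alkylated with 19 at C5 to give the open-chain bromodienone F2 together with its C5 epimer F3, and the two are separated by chromatography. F2 is coupled with 21 (Pd2(dba)3, AsPh3, CuI) to the open-chain prenylated dienone F4. In formic acid the free isopropenyl group of F4 first closes onto O9, which is 22 formed in the flask, and the O-to-C shift then follows, so the route is rejoined at 23.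

Step 16 needs a boat-like closure to reach the 7-endo ring. Closure at the aroyl-bearing C3, or loss of the C7 proton from the cation, would divert material. The fallback sets out from 20 and closes the ring onto an unsubstituted, more nucleophilic and less hindered C1. The bromine of 20 is removed with Na2S2O3 to the C1–H pyranodienone F5. Formic acid then converts F5 into the bridgehead C–H bicycle F6. F6 is deprotonated with excess lithium 2,2,6,6-tetramethylpiperidide (enolate plus bridgehead carbanion) and alkylated with 4, which can only occur with retention at the bridgehead, and the route is rejoined at 23.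

Step 15 may suffer from bromine transfer from the α-bromo vinylogous acid to the stannane or from protodestannylation by the acidic enol. The fallback replaces the cross-coupling by polar chemistry and sets out from 20. Halophilic reduction with Na2S2O3 gives the C1–H pyranodienone F5. Its potassium enolate (K2CO3, acetone) is C-prenylated with 4 at C1, and the route is rejoined at 22.

Further compounds
F1 | step 14 | {3-bromo-2,4,6-trihydroxy-5-[(2R)-5-methyl-2-(prop-1-en-2-yl)hex-4-en-1-yl]phenyl}(2,2-di-tert-butyl-1,3,2-benzodioxasilol-5-yl)methanone | C=C(C)[C@H](CC=C(C)C)Cc1c(O)c(Br)c(O)c(C(=O)c2ccc3O[Si](C(C)(C)C)(C(C)(C)C)Oc3c2)c1O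
F2 | step 14 | open-chain bromodienone, 4-bromo-2-[(2,2-di-tert-butyl-1,3,2-benzodioxasilol-5-yl)carbonyl]-3,5-dihydroxy-6-[(2R)-lavandulyl]-6-[(iodomethyl-oxolanyl)methyl]cyclohexa-2,4-dien-1-one, C6 epimer with the configuration of C5 in 20 | O=C(c1ccc2O[Si](C(C)(C)C)(C(C)(C)C)Oc2c1)C1=C(O)C(Br)=C(O)[C@@](C[C@@H](CC=C(C)C)C(C)=C)(C[C@H]2C[C@H](C(C)=C)OC2(C)CI)C1=O
F3 | step 14 | C6 epimer of F2 (discarded) | O=C(c1ccc2O[Si](C(C)(C)C)(C(C)(C)C)Oc2c1)C1=C(O)C(Br)=C(O)[C@](C[C@@H](CC=C(C)C)C(C)=C)(C[C@H]2C[C@H](C(C)=C)OC2(C)CI)C1=O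
F4 | step 14 | open-chain prenylated dienone, F2 with 3-methylbut-2-en-1-yl in place of bromine | O=C(c1ccc2O[Si](C(C)(C)C)(C(C)(C)C)Oc2c1)C1=C(O)C(CC=C(C)C)=C(O)[C@@](C[C@@H](CC=C(C)C)C(C)=C)(C[C@H]2C[C@H](C(C)=C)OC2(C)CI)C1=O
F5 | step 15 | C1–H pyranodienone, 20 with hydrogen in place of bromine | O=C(c1ccc2O[Si](C(C)(C)C)(C(C)(C)C)Oc2c1)C1=C(O)C=C2OC(C)(C)[C@H](CC=C(C)C)C[C@]2(C[C@H]3C[C@H](C(C)=C)OC3(C)CI)C1=O
F6 | step 16 | bridgehead C–H bicycle, 23 with hydrogen in place of the C1 prenyl group | ICC5(C)O[C@@H](C(C)=C)C[C@@H]5C[C@@]12C[C@@H](CC=C(C)C)C(C)(C)[C@@H](C(=O)C(C(=O)c3ccc4O[Si](C(C)(C)C)(C(C)(C)C)Oc4c3)=C1O)C2=O
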